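**Retrosynthetic overview**

1. Ring letters: A = terminal 3,5-dihydroxyphenoxy ring, B = central tris(aryloxy)phenol ring, C = the two 2,6-dihydroxy-1,4-phenylenedioxy rings, D–E = the two hexaoxygenated biphenyls. All eight benzene rings are bought; none is built.
2. Target ⇒ its nonadeca-O-methyl ether; global BBr3 demethylation comes last.
3. Both B–O–C ethers are cut: twofold Ullmann coupling of a C–D–E phenol onto the 1,3-dibromide of the A–B ether, which itself comes from a Chan–Lam–Evans coupling.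
4. C–D–E phenol ⇒ aldehyde (Dakin; CHO is the masked ring C phenol) ⇒ D–E Suzuki coupling on a ring D bromide ⇒ ring-selective bromination ⇒ C–O–D Ullmann coupling.
5. Order of joining: C–O–D, then D–E, unmask the ring C OH; A–O–B separately; 2 × B–O–C; deprotect.

Assumption: the target has no stereocentre and no stereogenic axis (each biaryl carries a symmetric 2,4,6-trihydroxyphenyl ring), so it is achiral and needs no stereocontrol; the five building blocks are taken as catalogue chemicals.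

**Route**

Step 1
Reactants: 1 2,4,6-trimethoxyphenol; 2 4-bromo-2,6-dimethoxybenzaldehyde
Product: 3 2,6-dimethoxy-4-(2,4,6-trimethoxyphenoxy)benzaldehyde
Conditions: CuI (10 mol%), picolinic acid (20 mol%), K3PO4 (2 equiv), DMSO, 90 °C, Ar
Reagents that add atoms: none
Why: Ullmann-type C–O coupling in which the CuI/picolinic acid system accepts the di-ortho-methoxy phenoxide, while the bromide of 2 is unhindered and activated by the para-formyl group that later serves as the masked ring C phenol.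

Step 2
Reactants: 3 2,6-dimethoxy-4-(2,4,6-trimethoxyphenoxy)benzaldehyde
Product: 4 4-(3-bromo-2,4,6-trimethoxyphenoxy)-2,6-dimethoxybenzaldehyde
Conditions: NBS (1.05 equiv), MeCN, 0 °C to rt, dark
Reagents that add atoms: N-bromosuccinimide, O=C1CCC(=O)N1Br
Why: Electrophilic aromatic bromination goes to ring D, whose free CH is ortho/ortho/para to three OMe groups and far more nucleophilic than the formyl-deactivated ring C, and the first bromine deactivates ring D against a second substitution.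

Step 3
Reactants: 4 4-(3-bromo-2,4,6-trimethoxyphenoxy)-2,6-dimethoxybenzaldehyde; 5 (2,4,6-trimethoxyphenyl)boronic acid
Product: 6 4-[(2,2',4,4',6,6'-hexamethoxybiphenyl-3-yl)oxy]-2,6-dimethoxybenzaldehyde
Conditions: 5 (2 equiv), Pd(OAc)2 (5 mol%), SPhos (10 mol%), K3PO4 (3 equiv), toluene/H2O 20:1, 100 °C, Ar
Reagents that add atoms: none
Why: Suzuki–Miyaura coupling in which the bulky electron-rich biarylphosphine drives oxidative addition into the electron-rich di-ortho-methoxy bromide and reductive elimination to the tetra-ortho-oxygenated biaryl, excess 5 offsetting protodeboronation; the new axis is not stereogenic because ring E is symmetric.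

Step 4
Reactants: 6 4-[(2,2',4,4',6,6'-hexamethoxybiphenyl-3-yl)oxy]-2,6-dimethoxybenzaldehyde
Product: 8 4-[(2,2',4,4',6,6'-hexamethoxybiphenyl-3-yl)oxy]-2,6-dimethoxyphenol, via aryl formate 7 (not isolated)
Conditions: mCPBA (1.1 equiv), CH2Cl2, 0 °C to rt; then Et3N, MeOH, rt
Reagents that add atoms: 3-chloroperoxybenzoic acid (mCPBA), OOC(=O)c1cccc(Cl)c1
Why: Dakin-type Baeyer–Villiger oxidation in which the electron-rich trioxygenated aryl group migrates in preference to hydride to give the aryl formate, whose amine-catalysed methanolysis frees the ring C phenol.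

Step 5
Reactants: 9 2,6-dibromo-4-methoxyphenol; 10 (3,5-dimethoxyphenyl)boronic acid
Product: 11 1,3-dibromo-2-(3,5-dimethoxyphenoxy)-5-methoxybenzene
Conditions: 10 (2 equiv), Cu(OAc)2 (30 mol%), pyridine (3 equiv), 4 Å MS, CH2Cl2, O2 (1 atm), rt
Reagents that add atoms: none
Why: Chan–Lam–Evans oxidative C–O coupling at divalent copper runs at room temperature, accepts 2,6-dihalophenols and leaves both aryl bromides untouched, with O2 as the terminal oxidant.

Step 6
Reactants: 11 1,3-dibromo-2-(3,5-dimethoxyphenoxy)-5-methoxybenzene; 8 4-[(2,2',4,4',6,6'-hexamethoxybiphenyl-3-yl)oxy]-2,6-dimethoxyphenol (2.4 equiv)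
Product: 13 1,3-bis{4-[(2,2',4,4',6,6'-hexamethoxybiphenyl-3-yl)oxy]-2,6-dimethoxyphenoxy}-2-(3,5-dimethoxyphenoxy)-5-methoxybenzene, via monoether monobromide 12 (not isolated)
Conditions: CuI (30 mol%), picolinic acid (60 mol%), K3PO4 (4 equiv), DMSO, 110 °C, Ar, 48 h
Reagents that add atoms: none
Why: Twofold Ullmann-type C–O coupling with a picolinate-ligated monovalent copper catalyst suited to 2,6-dimethoxyphenoxides and ortho-substituted aryl bromides; the two C–Br bonds of 11 are equivalent, so no selectivity question arises.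

Step 7
Reactants: 13 1,3-bis{4-[(2,2',4,4',6,6'-hexamethoxybiphenyl-3-yl)oxy]-2,6-dimethoxyphenoxy}-2-(3,5-dimethoxyphenoxy)-5-methoxybenzene
Product: 15 CNP0227063.0, via per(dibromoboryl) ether 14 (not isolated)
Conditions: BBr3 (1 M in CH2Cl2, 60 equiv), CH2Cl2, −78 °C to rt, 48 h, Ar; then ice-water; degassed work-up, Sephadex LH-20 (MeOH)
Reagents that add atoms: none
Why: Lewis-acid ether cleavage in which BBr3 coordinates each methoxy oxygen and bromide removes the methyl group by SN2 attack, whereas diaryl ether and biaryl bonds offer no sp3 carbon and survive; hydrolysis of the aryloxyboron intermediate frees the nineteen phenols, and no stereocentre is present or created.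

**Compound list**

1 | 2,4,6-trimethoxyphenol | COc1cc(OC)c(O)c(OC)c1 | starting material
2 | 4-bromo-2,6-dimethoxybenzaldehyde | O=Cc1c(OC)cc(Br)cc1OC | starting material
3 | 2,6-dimethoxy-4-(2,4,6-trimethoxyphenoxy)benzaldehyde | COc1cc(OC)c(Oc2cc(OC)c(C=O)c(OC)c2)c(OC)c1 | intermediate
4 | 4-(3-bromo-2,4,6-trimethoxyphenoxy)-2,6-dimethoxybenzaldehyde | COc1cc(OC)c(Oc2cc(OC)c(C=O)c(OC)c2)c(OC)c1Br | intermediate
5 | (2,4,6-trimethoxyphenyl)boronic acid | COc1cc(OC)c(B(O)O)c(OC)c1 | starting material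
6 | 4-[(2,2',4,4',6,6'-hexamethoxybiphenyl-3-yl)oxy]-2,6-dimethoxybenzaldehyde | COc1cc(OC)c(Oc2cc(OC)c(C=O)c(OC)c2)c(OC)c1-c1c(OC)cc(OC)cc1OC | intermediate
7 | 4-[(2,2',4,4',6,6'-hexamethoxybiphenyl-3-yl)oxy]-2,6-dimethoxyphenyl formate | COc1cc(OC)c(Oc2cc(OC)c(OC=O)c(OC)c2)c(OC)c1-c1c(OC)cc(OC)cc1OC | intermediate
8 | 4-[(2,2',4,4',6,6'-hexamethoxybiphenyl-3-yl)oxy]-2,6-dimethoxyphenol | COc1cc(OC)c(Oc2cc(OC)c(O)c(OC)c2)c(OC)c1-c1c(OC)cc(OC)cc1OC | intermediate
9 | 2,6-dibromo-4-methoxyphenol | COc1cc(Br)c(O)c(Br)c1 | starting material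
10 | (3,5-dimethoxyphenyl)boronic acid | COc1cc(OC)cc(B(O)O)c1 | starting material
11 | 1,3-dibromo-2-(3,5-dimethoxyphenoxy)-5-methoxybenzene | COc1cc(OC)cc(Oc2c(Br)cc(OC)cc2Br)c1 | intermediate
12 | 1-bromo-2-(3,5-dimethoxyphenoxy)-3-{4-[(2,2',4,4',6,6'-hexamethoxybiphenyl-3-yl)oxy]-2,6-dimethoxyphenoxy}-5-methoxybenzene | COc1cc(OC)cc(Oc2c(Br)cc(OC)cc2Oc2c(OC)cc(Oc3c(OC)cc(OC)c(-c4c(OC)cc(OC)cc4OC)c3OC)cc2OC)c1 | intermediate
13 | 1,3-bis{4-[(2,2',4,4',6,6'-hexamethoxybiphenyl-3-yl)oxy]-2,6-dimethoxyphenoxy}-2-(3,5-dimethoxyphenoxy)-5-methoxybenzene (nonadeca-O-methyl ether of the target) | COc1cc(OC)cc(Oc2c(Oc3c(OC)cc(Oc4c(OC)cc(OC)c(-c5c(OC)cc(OC)cc5OC)c4OC)cc3OC)cc(OC)cc2Oc2c(OC)cc(Oc3c(OC)cc(OC)c(-c4c(OC)cc(OC)cc4OC)c3OC)cc2OC)c1 | intermediate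
14 | target skeleton in which each of the nineteen phenolic oxygens carries a BBr2 group (formal per(dibromoboryl) ether) | BrB(Br)Oc1cc(OB(Br)Br)cc(Oc2c(Oc3c(OB(Br)Br)cc(Oc4c(OB(Br)Br)cc(OB(Br)Br)c(-c5c(OB(Br)Br)cc(OB(Br)Br)cc5OB(Br)Br)c4OB(Br)Br)cc3OB(Br)Br)cc(OB(Br)Br)cc2Oc2c(OB(Br)Br)cc(Oc3c(OB(Br)Br)cc(OB(Br)Br)c(-c4c(OB(Br)Br)cc(OB(Br)Br)cc4OB(Br)Br)c3OB(Br)Br)cc2OB(Br)Br)c1 | intermediate
15 | CNP0227063.0: 2-(3,5-dihydroxyphenoxy)-1,3-bis{4-[(2,2',4,4',6,6'-hexahydroxybiphenyl-3-yl)oxy]-2,6-dihydroxyphenoxy}-5-hydroxybenzene (achiral) | Oc1cc(O)cc(Oc2c(Oc3c(O)cc(Oc4c(O)cc(O)c(-c5c(O)cc(O)cc5O)c4O)cc3O)cc(O)cc2Oc2c(O)cc(Oc3c(O)cc(O)c(-c4c(O)cc(O)cc4O)c3O)cc2O)c1 | target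

**Step count and risk**

Total steps: 7. Longest linear sequence: 6 (steps 1, 2, 3, 4, 6, 7); step 5 is a one-step side branch.

The three steps most likely to fail:

Step 3 (Suzuki coupling to a tetra-ortho-oxygenated biaryl on the very electron-rich, hindered bromide 4, with a boronic acid prone to protodeboronation). The fallback forms the biaryl first on a formyl-activated bromide and the ether second; it sets out from boronic acid 5 and comes back at 6. Commercial 2,4,6-trimethoxybenzaldehyde is brominated (NBS, MeCN, 0 °C) to 3-bromo-2,4,6-trimethoxybenzaldehyde F1, whose C–Br bond is activated towards oxidative addition by the formyl group. Suzuki–Miyaura coupling of F1 with 5 (Pd(OAc)2, SPhos, K3PO4, toluene, 100 °C) gives 2,2',4,4',6,6'-hexamethoxybiphenyl-3-carbaldehyde F2. Dakin oxidation (mCPBA, CH2Cl2; then Et3N, MeOH) passes through 2,2',4,4',6,6'-hexamethoxybiphenyl-3-yl formate F3 to 2,2',4,4',6,6'-hexamethoxybiphenyl-3-ol F4. Ullmann coupling of F4 with 2 under the step 1 conditions then gives 6.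

Step 6 (two successive Ullmann etherifications between a hindered 2,6-dimethoxyphenol and ortho-aryloxy aryl bromides; the second, on 12, is the most congested bond of the synthesis). The fallback replaces copper coupling at ring B by nucleophilic aromatic substitution and attaches ring A last; it sets out from 8 and comes back at 13. The potassium phenoxide of 8 (2.2 equiv; K2CO3, DMSO, 110 °C) displaces both ortho-fluorides of commercial 2,6-difluoro-4-methoxybenzaldehyde (SNAr, each fluoride activated by the ortho formyl group) to give 4-methoxy-2,6-bis{4-[(2,2',4,4',6,6'-hexamethoxybiphenyl-3-yl)oxy]-2,6-dimethoxyphenoxy}benzaldehyde F5. Dakin oxidation (mCPBA; then Et3N, MeOH) leads through 4-methoxy-2,6-bis{4-[(2,2',4,4',6,6'-hexamethoxybiphenyl-3-yl)oxy]-2,6-dimethoxyphenoxy}phenyl formate F6 to 4-methoxy-2,6-bis{4-[(2,2',4,4',6,6'-hexamethoxybiphenyl-3-yl)oxy]-2,6-dimethoxyphenoxy}phenol F7. Chan–Lam–Evans coupling of F7 with 10 (Cu(OAc)2, pyridine, 4 Å MS, CH2Cl2, O2) gives 13.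

Step 7 (nineteen-fold demethylation; insoluble borate intermediates can stall it, and the free polyphenol is air-sensitive and hard to purify). The fallback isolates the product through its peracetate instead of directly; it sets out from 13 and comes back at 15. After BBr3 treatment and aqueous quench as in step 7 (again through 14), the crude polyphenol is not purified but acetylated (Ac2O, pyridine, DMAP, rt) to the nonadeca-O-acetate of the target F8. This is stable and chromatographable on silica, so under-demethylated material can be separated and resubmitted. Acid-catalysed methanolysis of pure F8 (HCl in degassed MeOH, 40 °C, Ar) and evaporation give 15.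

**Further compounds**

F1 | step 3 | 3-bromo-2,4,6-trimethoxybenzaldehyde | COc1cc(OC)c(C=O)c(OC)c1Br
F2 | step 3 | 2,2',4,4',6,6'-hexamethoxybiphenyl-3-carbaldehyde | COc1cc(OC)c(C=O)c(OC)c1-c1c(OC)cc(OC)cc1OC
F3 | step 3 | 2,2',4,4',6,6'-hexamethoxybiphenyl-3-yl formate | COc1cc(OC)c(OC=O)c(OC)c1-c1c(OC)cc(OC)cc1OC
F4 | step 3 | 2,2',4,4',6,6'-hexamethoxybiphenyl-3-ol | COc1cc(OC)c(O)c(OC)c1-c1c(OC)cc(OC)cc1OC
F5 | step 6 | 4-methoxy-2,6-bis{4-[(2,2',4,4',6,6'-hexamethoxybiphenyl-3-yl)oxy]-2,6-dimethoxyphenoxy}benzaldehyde | COc1cc(Oc2c(OC)cc(Oc3c(OC)cc(OC)c(-c4c(OC)cc(OC)cc4OC)c3OC)cc2OC)c(C=O)c(Oc2c(OC)cc(Oc3c(OC)cc(OC)c(-c4c(OC)cc(OC)cc4OC)c3OC)cc2OC)c1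
F6 | step 6 | 4-methoxy-2,6-bis{4-[(2,2',4,4',6,6'-hexamethoxybiphenyl-3-yl)oxy]-2,6-dimethoxyphenoxy}phenyl formate | COc1cc(Oc2c(OC)cc(Oc3c(OC)cc(OC)c(-c4c(OC)cc(OC)cc4OC)c3OC)cc2OC)c(OC=O)c(Oc2c(OC)cc(Oc3c(OC)cc(OC)c(-c4c(OC)cc(OC)cc4OC)c3OC)cc2OC)c1
F7 | step 6 | 4-methoxy-2,6-bis{4-[(2,2',4,4',6,6'-hexamethoxybiphenyl-3-yl)oxy]-2,6-dimethoxyphenoxy}phenol | COc1cc(Oc2c(OC)cc(Oc3c(OC)cc(OC)c(-c4c(OC)cc(OC)cc4OC)c3OC)cc2OC)c(O)c(Oc2c(OC)cc(Oc3c(OC)cc(OC)c(-c4c(OC)cc(OC)cc4OC)c3OC)cc2OC)c1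
F8 | step 7 | nonadeca-O-acetate of the target (every OH of 15 as OAc) | CC(=O)Oc1cc(OC(C)=O)cc(Oc2c(Oc3c(OC(C)=O)cc(Oc4c(OC(C)=O)cc(OC(C)=O)c(-c5c(OC(C)=O)cc(OC(C)=O)cc5OC(C)=O)c4OC(C)=O)cc3OC(C)=O)cc(OC(C)=O)cc2Oc2c(OC(C)=O)cc(Oc3c(OC(C)=O)cc(OC(C)=O)c(-c4c(OC(C)=O)cc(OC(C)=O)cc4OC(C)=O)c3OC(C)=O)cc2OC(C)=O)c1
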